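**Strategy.** The ester bond divides nardostachysin into an iridoid triol and a guaiadienoic acid (guaiane numbering: C1/C5 ring fusion, C4 methyl, C7 isopropyl, C10 carboxyl-bearing). Everything rests on the C5–C6 bond of the seven-membered ring C1–C5–C6–C7–C8–C9–C10. Since C7=C8 is allylic to C6 and C10 can be carried as a ketone, this ring is the [3,3] product of a cis-1-cyclopentenyl-2-alkenylcyclopropanolate whose three-membered ring is C8–C9–C10. One anionic oxy-Cope step closes the ring, places C7=C8, sets C5 and, on protonation, C1. The precursor, a cyclopropanol, comes in one step from an ester and a diene.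

Key step: step 5

Remark: the sense of induction of (R)-p-tol-BINAP (step 1) and (R)-BTM (step 9) is assumed to be the one drawn. If the opposite sense is found, the antipodal ligand is taken. The enantiomer of TADDOL in step 4 is chosen so that the (1R,2S)-cyclopropanol is formed.

Locants: guaiane numbering in steps 1–7, cyclopenta[c]pyran locants in steps 8–15.

## Guaiane acid (steps 1–7)

Step 1
Reactants: 1 3-methylcyclopent-2-en-1-one
Product: 4 (3R)-3-methylcyclopent-1-en-1-yl trifluoromethanesulfonate, via bis-enoxysilane 2 (not isolated), via lithium enolate 3 (not isolated)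
Conditions: CuCl, NaOtBu, (R)-p-tol-BINAP (5 mol % each), Ph2SiH2 (0.55 equiv), toluene, −78 °C; MeLi, THF, 0 °C; PhNTf2, −78 °C to rt
Reagents that add atoms: N-phenylbis(trifluoromethanesulfonimide) O=S(=O)(N(c1ccccc1)S(=O)(=O)C(F)(F)F)C(F)(F)F
Why: Copper hydride catalysed asymmetric conjugate reduction delivers hydride to one face of C4 under ligand control and leaves the enol ether regiospecifically between C1 and C5, and Si–O cleavage followed by O-triflation keeps that regiochemistry.

Step 2
Reactants: 4 (3R)-3-methylcyclopent-1-en-1-yl trifluoromethanesulfonate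
Product: 5 methyl (3R)-3-methylcyclopent-1-ene-1-carboxylate
Conditions: Pd(OAc)2 (3 mol %), PPh3, CO (1 atm), MeOH, Et3N, DMF, rt
Reagents that add atoms: carbon monoxide [C-]#[O+]; methanol CO
Why: Palladium-catalysed alkoxycarbonylation of an enol triflate (oxidative addition, CO insertion, methanolysis) should not touch the allylic C4 stereocentre.

Step 3
Reactants: 6 3-methylbut-1-yne
Product: 7 2-isopropylbuta-1,3-diene
Conditions: Grubbs II catalyst (2 mol %), ethylene (1 atm), CH2Cl2, rt
Reagents that add atoms: ethylene C=C
Why: Ruthenium-catalysed cross enyne metathesis of a terminal alkyne with ethylene gives the 2-substituted 1,3-diene directly.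

Step 4
Reactants: 5 methyl (3R)-3-methylcyclopent-1-ene-1-carboxylate; 7 2-isopropylbuta-1,3-diene
Product: 8 (1R,2S)-1-[(3R)-3-methylcyclopent-1-en-1-yl]-2-(3-methylbut-1-en-2-yl)cyclopropan-1-ol (the two alkenyl groups cis)
Conditions: Ti(OiPr)4 and the appropriate enantiomer of TADDOL (1.1 equiv each, toluene, iPrOH stripped); 7 (3 equiv), c-C5H9MgCl (2.5 equiv), THF, −20 °C to rt; cold aqueous work-up
Reagents that add atoms: none
Why: In this Kulinkovich–Cha hydroxycyclopropanation, ligand exchange places titanium on the monosubstituted vinyl group of 7, the titanacyclopropane acts as a 1,2-dicarbanion toward the ester with the inherent cis selectivity of the reaction, and the TADDOLate (not the remote C4 centre) should select the (1R,2S) pair, the minor cis diastereomer being removed by chromatography.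

Step 5
Reactants: 8 (1R,2S)-1-[(3R)-3-methylcyclopent-1-en-1-yl]-2-(3-methylbut-1-en-2-yl)cyclopropan-1-ol
Product: 11 (1R,3aS,8aR)-1-methyl-7-isopropyl-2,3,3a,5,8,8a-hexahydroazulen-4(1H)-one (H1 H4 H5 all cis in guaiane numbering), via potassium cyclopropanolate 9 (not isolated), via potassium enolate 10 (not isolated)
Conditions: KHMDS (1.1 equiv), 18-crown-6, THF, −78 to −20 °C; AcOH in THF, −78 °C
Reagents that add atoms: none
Why: Deprotonation gives cyclopropanolate 9, whose two cis alkenyl groups fold over the three-membered ring and undergo a concerted anionic oxy-Cope ([3,3]-sigmatropic) shift in which the strained C8–C10 bond breaks while C5 of the cyclopentene and the CH2 terminus C6 join. The closest known reaction type is the divinylcyclopropane–cycloheptadiene rearrangement in its oxy-Cope version, shown for cis-1,2-dialkenylcyclopropanols. The seven-membered ring closes through the endo-boat transition state, the only one that gives two cis ring alkenes (C7=C8 and the enolate C1=C10). C5 is controlled by the (1R,2S) cyclopropane configuration, which forces C6 onto the cyclopentene face that carries the C4 methyl group, a contra-steric result that an intermolecular addition would not give. C1 is set by kinetic protonation of enolate 10 at −78 °C on the open face that bears H4 and H5, which gives the cis-fused all-cis triad. The step needs the [3,3] shift to outrun homoenolate ring opening, which the cis geometry, ring strain and alkoxide acceleration secure, and the product must be kept from base so that C1 and the β,γ-alkene do not move.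

Step 6
Reactants: 11 (1R,3aS,8aR)-1-methyl-7-isopropyl-2,3,3a,5,8,8a-hexahydroazulen-4(1H)-one
Product: 13 (1R,3aS,8aR)-1-methyl-7-isopropyl-1,2,3,3a,8,8a-hexahydroazulen-4-yl trifluoromethanesulfonate, via potassium dienolate 12 (not isolated)
Conditions: 11 added to KHMDS (1.05 equiv), THF, −78 °C; PhNTf2, −78 to 0 °C
Reagents that add atoms: N-phenylbis(trifluoromethanesulfonimide) O=S(=O)(N(c1ccccc1)S(=O)(=O)C(F)(F)F)C(F)(F)F
Why: Kinetic deprotonation removes the doubly activated (α-keto and allylic) C9–H rather than the hindered C1–H, and enol triflate formation on the linear dienolate gives the C10=C9–C8=C7 dienyl triflate with C1 untouched.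

Step 7
Reactants: 13 (1R,3aS,8aR)-1-methyl-7-isopropyl-1,2,3,3a,8,8a-hexahydroazulen-4-yl trifluoromethanesulfonate
Product: 14 (1R,3aS,8aR)-1-methyl-7-isopropyl-1,2,3,3a,8,8a-hexahydroazulene-4-carboxylic acid
Conditions: Pd(OAc)2 (5 mol %), dppf, CO (1 atm), H2O, Et3N, DMF, 40 °C
Reagents that add atoms: carbon monoxide [C-]#[O+]; water O
Why: Palladium-catalysed hydroxycarbonylation of the dienyl triflate installs C14 on C10 with retention of the diene and without a base strong enough to reach any stereocentre.

## Iridoid triol (steps 8–15)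

Step 8
Reactants: 15 furfuryl alcohol
Product: 16 6-hydroxy-2H-pyran-3(6H)-one (racemic, anomerising hemiacetal)
Conditions: mCPBA, CH2Cl2, 0 °C to rt
Reagents that add atoms: 3-chloroperoxybenzoic acid O=C(OO)c1cccc(Cl)c1
Why: Achmatowicz rearrangement, in which oxidative opening of the furan to the ene-dione is followed by closure through the carbinol oxygen.

Step 9
Reactants: 16 6-hydroxy-2H-pyran-3(6H)-one
Product: 17 (2R)-5-oxo-5,6-dihydro-2H-pyran-2-yl 2-methylpropanoate
Conditions: (R)-BTM (5 mol %), (iPrCO)2O, iPr2NEt, toluene, 0 °C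
Reagents that add atoms: isobutyric anhydride CC(C)C(=O)OC(=O)C(C)C
Why: In this isothiourea-catalysed acylative dynamic kinetic resolution the hemiacetal epimerises through its open form while the chiral acylammonium ion acylates one enantiomer only, which sets the acetal carbon as R.

Step 10
Reactants: 17 (2R)-5-oxo-5,6-dihydro-2H-pyran-2-yl 2-methylpropanoate; 18 ethyl buta-2,3-dienoate
Product: 19 ethyl (1R,4aR,7aR)-1-(isobutyryloxy)-4-oxo-1,3,4,4a,5,7a-hexahydrocyclopenta[c]pyran-7-carboxylate
Conditions: PPh3 (10 mol %), toluene, 110 °C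
Reagents that add atoms: none
Why: In the Lu phosphine-catalysed [3+2] annulation the α-carbon of the phosphonium dienolate adds to the enone β-carbon (C7a) and closure at C4a follows, both on the face anti to the acyloxy group, which sets the cis ring fusion (4aR,7aR).

Step 11
Reactants: 19 ethyl (1R,4aR,7aR)-1-(isobutyryloxy)-4-oxo-1,3,4,4a,5,7a-hexahydrocyclopenta[c]pyran-7-carboxylate
Product: 20 ethyl (1R,4aR,7aR)-1-(isobutyryloxy)-4-methylidene-1,3,4,4a,5,7a-hexahydrocyclopenta[c]pyran-7-carboxylate
Conditions: Ph3PCH3Br, KHMDS, THF, 0 °C; then 19, −78 to 0 °C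
Reagents that add atoms: methyltriphenylphosphonium bromide C[P+](c1ccccc1)(c1ccccc1)c1ccccc1.[Br-]
Why: Wittig methylenation takes the ketone far faster than the two esters, and the epimerisable C4a is safe because the cis fusion is also the stable one.

Step 12
Reactants: 20 ethyl (1R,4aR,7aR)-1-(isobutyryloxy)-4-methylidene-1,3,4,4a,5,7a-hexahydrocyclopenta[c]pyran-7-carboxylate
Product: 21 (4aR,7aR)-7-(hydroxymethyl)-4-methylidene-1,3,4,4a,5,7a-hexahydrocyclopenta[c]pyran-1-ol (anomeric mixture)
Conditions: DIBAL-H (4.5 equiv), CH2Cl2, −78 °C; Rochelle salt work-up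
Reagents that add atoms: none
Why: DIBAL-H reduction takes the enoate to the allylic alcohol and cleaves the anomeric ester to an aluminium lactolate that should hold at −78 °C and give the lactol on work-up, with C4a and C7a untouched.

Step 13
Reactants: 21 (4aR,7aR)-7-(hydroxymethyl)-4-methylidene-1,3,4,4a,5,7a-hexahydrocyclopenta[c]pyran-1-ol
Product: 22 (4aR,7aR)-7-(hydroxymethyl)-4-methylidene-4,4a,5,7a-tetrahydrocyclopenta[c]pyran-1(3H)-one
Conditions: Ag2CO3 on Celite, toluene, 80 °C, short contact time
Reagents that add atoms: none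
Why: Fétizon oxidation is chosen because lactols are the most reactive substrate class for this reagent, so the lactone should form before the allylic alcohol is attacked.

Step 14
Reactants: 22 (4aR,7aR)-7-(hydroxymethyl)-4-methylidene-4,4a,5,7a-tetrahydrocyclopenta[c]pyran-1(3H)-one
Product: 25 (4aR,6S,7S,7aR)-7-hydroxy-7-(hydroxymethyl)-4-methylidene-1-oxooctahydrocyclopenta[c]pyran-6-yl acetate (regioisomeric monoacetates converge in step 15), via iodo acetate 23 (not isolated), via acetoxonium acetate 24 (not isolated)
Conditions: I2 (1.0 equiv), AgOAc (2.2 equiv), AcOH, rt, dark; then H2O, 90 °C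
Reagents that add atoms: silver acetate CC(=O)[O-].[Ag+]; water O
Why: In the Woodward cis-hydroxylation the iodonium ion forms on the convex face (that of H4a and H7a) of the more nucleophilic trisubstituted alkene, acetate opens it at tertiary C7 from the concave face, and silver-assisted displacement of iodide by that acetate gives the concave-face acetoxonium ion that water opens, so both C–O bonds end cis to the lactone ring and CH2OH ends on the convex face.

Step 15
Reactants: 25 (4aR,6S,7S,7aR)-7-hydroxy-7-(hydroxymethyl)-4-methylidene-1-oxooctahydrocyclopenta[c]pyran-6-yl acetate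
Product: 26 (4aR,6S,7S,7aR)-6,7-dihydroxy-7-(hydroxymethyl)-4-methylidenehexahydrocyclopenta[c]pyran-1(3H)-one
Conditions: K2CO3 (cat.), MeOH, 0 °C; Amberlyst-15 (H+) neutralisation
Reagents that add atoms: none
Why: Zemplén-type transesterification removes the acetate, and any opened δ-lactone recloses on acidification because the only other lactones within reach would be strained (bridged through O6 or trans-fused through the CH2OH oxygen).

## Coupling

Step 16
Reactants: 14 (1R,3aS,8aR)-1-methyl-7-isopropyl-1,2,3,3a,8,8a-hexahydroazulene-4-carboxylic acid; 26 (4aR,6S,7S,7aR)-6,7-dihydroxy-7-(hydroxymethyl)-4-methylidenehexahydrocyclopenta[c]pyran-1(3H)-one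
Product: 27 nardostachysin
Conditions: 2-methyl-6-nitrobenzoic anhydride, DMAP, Et3N, CH2Cl2, 0 °C to rt
Reagents that add atoms: none
Why: Shiina esterification (mixed anhydride, DMAP acyl transfer) should acylate the only primary hydroxyl, since the secondary one sits on the concave face and the third is tertiary.

## Compound list

1 | 3-methylcyclopent-2-en-1-one | CC1=CC(=O)CC1 | starting material
2 | bis{[(3R)-3-methylcyclopent-1-en-1-yl]oxy}diphenylsilane | C[C@@H]1CCC(O[Si](OC2=C[C@H](C)CC2)(c2ccccc2)c2ccccc2)=C1 | intermediate
3 | lithium (3R)-3-methylcyclopent-1-en-1-olate | [Li+].C[C@@H]1CCC([O-])=C1 | intermediate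
4 | (3R)-3-methylcyclopent-1-en-1-yl triflate | C[C@@H]1CCC(OS(=O)(=O)C(F)(F)F)=C1 | intermediate
5 | methyl (3R)-3-methylcyclopent-1-ene-1-carboxylate | C[C@@H]1CCC(C(=O)OC)=C1 | intermediate
6 | 3-methylbut-1-yne | CC(C)C#C | starting material
7 | 2-isopropylbuta-1,3-diene | C=CC(=C)C(C)C | intermediate
8 | (1R,2S)-cis-dialkenylcyclopropanol | O[C@]1(C2=C[C@H](C)CC2)C[C@H]1C(=C)C(C)C | intermediate
9 | potassium salt of 8 | [K+].[O-][C@]1(C2=C[C@H](C)CC2)C[C@H]1C(=C)C(C)C | intermediate
10 | potassium C1=C10 enolate of 11 | [K+].[O-]C1=C2CC[C@@H](C)[C@H]2CC(C(C)C)=CC1 | intermediate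
11 | (1R,3aS,8aR)-hexahydroazulen-4-one | O=C1CC=C(C(C)C)C[C@@H]2[C@H](C)CC[C@H]12 | intermediate
12 | potassium C10=C9–C8=C7 dienolate | [K+].[O-]C1=CC=C(C(C)C)C[C@@H]2[C@H](C)CC[C@H]12 | intermediate
13 | dienyl triflate | O=S(=O)(OC1=CC=C(C(C)C)C[C@@H]2[C@H](C)CC[C@H]12)C(F)(F)F | intermediate
14 | guaia-7,9-dien-14-oic acid | OC(=O)C1=CC=C(C(C)C)C[C@@H]2[C@H](C)CC[C@H]12 | intermediate
15 | furfuryl alcohol | OCc1ccco1 | starting material
16 | 6-hydroxy-2H-pyran-3(6H)-one | O=C1COC(O)C=C1 | intermediate
17 | (2R)-5-oxo-5,6-dihydro-2H-pyran-2-yl isobutyrate | O=C1CO[C@H](OC(=O)C(C)C)C=C1 | intermediate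
18 | ethyl buta-2,3-dienoate | C=C=CC(=O)OCC | starting material
19 | [3+2] adduct (4-ketone) | O=C1CO[C@H](OC(=O)C(C)C)[C@H]2C(C(=O)OCC)=CC[C@@H]12 | intermediate
20 | 4-methylidene diester | C=C1CO[C@H](OC(=O)C(C)C)[C@H]2C(C(=O)OCC)=CC[C@@H]12 | intermediate
21 | lactol allylic alcohol | C=C1COC(O)[C@H]2C(CO)=CC[C@@H]12 | intermediate
22 | lactone allylic alcohol | C=C1COC(=O)[C@H]2C(CO)=CC[C@@H]12 | intermediate
23 | 7-acetoxy-6-iodo lactone (I convex, OAc concave) | C=C1COC(=O)[C@@H]2[C@H]1C[C@@H](I)[C@@]2(OC(C)=O)CO | intermediate
24 | concave-face 6,7-acetoxonium acetate | C=C1COC(=O)[C@@H]2[C@H]1C[C@@H]3OC(C)=[O+][C@]23CO.CC(=O)[O-] | intermediate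
25 | cis-diol 6-monoacetate | C=C1COC(=O)[C@@H]2[C@H]1C[C@H](OC(C)=O)[C@@]2(O)CO | intermediate
26 | iridoid triol | C=C1COC(=O)[C@@H]2[C@H]1C[C@H](O)[C@@]2(O)CO | intermediate
27 | nardostachysin | C=C1COC(=O)[C@@H]2[C@H]1C[C@H](O)[C@@]2(O)COC(=O)C1=CC=C(C(C)C)C[C@@H]2[C@H](C)CC[C@H]12 | target

Total step count: 16. Longest linear sequence: 9 (steps 8–16).

## Steps most likely to fail

**Step 4.** The low-valent titanium may bind diene 7 as an η4-complex or add to the enoate in a conjugate sense. Facial discrimination by the TADDOLate may also be weak.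

**Step 14.** Iodonium formation may compete at the exocyclic methylene, or the lactone carbonyl may take part at C6, and either would erode the concave-face cis-diol. The fallback goes by inversion at C7 and then directed reduction at C6. It sets out from 22 and returns at 26.
- VO(acac)2/tBuOOH epoxidises only the allylic-alcohol alkene on the convex face to give the convex-face 6,7-epoxy alcohol F1.
- Dilute HClO4 in aqueous THF opens it at tertiary C7 with inversion to give the 6-epi-triol F2.
- Bu2SnO followed by NBS oxidises the secondary hydroxyl of the stannylene acetal to give the 6-keto-7-hydroxy lactone F3.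
- Me4NBH(OAc)3 bound to the primary hydroxyl delivers hydride on the convex face (Evans–Saksena reduction) to give 26.

**Step 13.** Oxidation of the allylic primary alcohol may compete with oxidation of the lactol. The fallback is exhaustive oxidation followed by selective 1,2-reduction. It sets out from 21 and returns at 22. MnO2 in CH2Cl2 takes both positions to give the lactone enal F4, and Luche reduction (NaBH4, CeCl3, MeOH, −78 °C) returns the allylic alcohol 22 without touching the lactone.

## Further compounds

F1 | step 14 | convex-face 6,7-epoxy alcohol | C=C1COC(=O)[C@@H]2[C@H]1C[C@H]3O[C@@]23CO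
F2 | step 14 | 6-epi-triol | C=C1COC(=O)[C@@H]2[C@H]1C[C@@H](O)[C@@]2(O)CO
F3 | step 14 | 6-keto-7-hydroxy lactone | C=C1COC(=O)[C@@H]2[C@H]1CC(=O)[C@@]2(O)CO
F4 | step 13 | lactone enal | C=C1COC(=O)[C@H]2C(C=O)=CC[C@@H]12
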